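## The problem

Compound 11 is 5,7-dihydroxy-3-(4-hydroxy-2-methoxyphenyl)-6,8-bis(3-methylbut-2-en-1-yl)-4H-chromen-4-one, an isoflavone: benzo ring A is fused to pyranone ring C along C4a–C8a, ring B sits on C3, and C2 carries hydrogen. It has no stereocentre and no olefin of defined geometry, so the task is regiochemical and one of functional-group tolerance. Ring A is hexasubstituted (hydroxyls on C5 and C7, prenyl groups on C6 and C8), and two prenyl groups cannot be placed cleanly on a finished 5,7-dihydroxyisoflavone. Each prenyl olefin lies ortho to a phenol: strong Brønsted or Lewis acids close them to 2,2-dimethylchromans, hydrogenation saturates them, and electrophilic halogen or strong oxidants attack them. The 2-unsubstituted pyranone is opened at C2 by hydroxide, and the 2'-methoxy group must stay while the 4'-oxygen is freed. The enabling feature is that ring C adds only two atoms to a salicylaldehyde: the acyl carbon C4 and the phenol oxygen O1 already sit on ring A, and the bridge C2=C3 that carries ring B is an arylalkyne once the formyl and phenol hydrogens are removed. The matching aldehyde derives from mirror-symmetric 2,4,6-trihydroxybenzaldehyde, whose two free ring carbons and two ortho hydroxyls are pairwise equivalent, so neither the prenyl positions nor the choice of the oxygen that becomes O1 is in question.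

## Retrosynthesis

**11 ⇒ 10.** The three phenolic O–H bonds are traced back to methoxymethyl ethers at O5, O7 and O4'. Benzyl ethers are excluded because hydrogenolysis would reduce the prenyl olefins and boron halides would cyclise them. Methyl ethers could not be told apart from the 2'-methoxy group. The forward step must cleave three aryl acetals with dilute methanolic HCl without adding the freed phenols to the neighbouring olefins.

**10 ⇒ 9.** The C2–H bond is replaced by C2–SiMe3. A terminal arylalkyne would give no reliable orientation in the annulation and would homocouple under divalent copper. The silyl group makes the alkyne internal, steers the insertion, and is removed by fluoride, to which the acetals and olefins are inert.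

**9 ⇒ 4 + 8.** C3–C4 and O1–C2 are cut together, which opens ring C and gives salicylaldehyde 4 and silylalkyne 8. The neighbouring cut at C3–C1' (cross-coupling of a 3-halochromone) would bring electrophilic halogen to the prenyl olefins or postpone prenylation. The deoxybenzoin cut needs a strongly acidic one-carbon insertion at C2. The chosen cut forms two bonds and the ring in one convergent operation from two fragments that are two steps each from purchasable materials. The forward reaction must cleave only the formyl C–H bond of 4 and insert 8 with its aryl-bearing carbon toward the acyl group.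

**4 ⇒ 3 ⇒ 1 + 2.** Two O–CH2 bonds are cut first. Of the three hydroxyls of 3, the one hydrogen-bonded to the formyl oxygen is the least nucleophilic and is left free as the future O1. The two aryl–CH2 bonds are then cut, giving aldehyde 1 and prenyl bromide 2. Because the two open ring positions of 1 are equivalent, C-alkylation can only give the required constitution; the price is a modest first step on inexpensive material.

**8 ⇒ 6 + 7; 6 ⇒ 5.** The C(sp2)–C(sp) bond is cut to aryl bromide 6 and ethynyltrimethylsilane 7 (Sonogashira coupling), and the acetal of 6 to 4-bromo-3-methoxyphenol 5. The bromine of 5 fixes the attachment point of ring B, and the methyl ether already distinguishes O2' from O4'.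

## Roads not taken

**Alternative 1:** Double Claisen rearrangement.
- **Cut:** the aryl–CH2 bonds at C6 and C8, traced back to tertiary allyl ethers in 3-[2-methoxy-4-(methoxymethoxy)phenyl]-5,7-bis[(2-methylbut-3-en-2-yl)oxy]-4H-chromen-4-one A1.
- **Forward step:** Eu(fod)3 would promote two aromatic [3,3] shifts. Each inverts the allyl unit, so linear prenyl groups arrive and both hydroxyls are freed, giving 5,7-dihydroxy-3-[2-methoxy-4-(methoxymethoxy)phenyl]-6,8-bis(3-methylbut-2-en-1-yl)-4H-chromen-4-one A2, one acetal cleavage from 11.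
- **Merits:** prenylation is late, avoids the unselective alkylation of a phloroglucinol, and leaves a single protecting group at the end.
- **Weak points:**
  - The O5 ether has only C6 as a free ortho position, while the O7 ether can go to C6 or C8. If O7 takes C6 first, the O5 group can only reach C8 by a Claisen–Cope path, which delivers a 1,1-dimethylallyl group there.
  - A1 needs two tertiary O-alkylations, one on the chelated and poorly nucleophilic 5-hydroxyl.
  - The isoflavone core must still be built by another ring C construction, so the sequence is longer.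
- **Comparison:** this road is better in protecting-group economy. The chosen plan sets against it the symmetry of 3, which removes every positional question, and a ring synthesis that is part of the same design.

**Alternative 2:** Anodic phenol–enaminone coupling.
- **Cut:** C3–C1' and O1–C2, giving (E)-3-(dimethylamino)-1-[2-hydroxy-4,6-bis(methoxymethoxy)-3,5-bis(3-methylbut-2-en-1-yl)phenyl]prop-2-en-1-one A3 and unprotected 3-methoxyphenol A4.
- **Forward step:** anodic oxidation of A4 to a phenoxonium ion, capture by the enaminone α-carbon para to the hydroxyl, then displacement of dimethylamine by the ring A hydroxyl. The product would be 3-(4-hydroxy-2-methoxyphenyl)-5,7-bis(methoxymethoxy)-6,8-bis(3-methylbut-2-en-1-yl)-4H-chromen-4-one A5.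
- **Merits:** no metal, no halide, no alkyne and no protecting group on ring B; C2 arrives as C–H. If it worked it would be two to three steps shorter than the chosen plan.
- **Weak points:**
  - A3 (tetraoxygenated arene, free phenol, enaminone, two trisubstituted olefins) should be oxidised at least as easily as A4.
  - The phenoxonium ion of A4 is also electrophilic ortho to the hydroxyl (para to the methoxy group).
  - A5 is an electron-rich phenol open to over-oxidation.
  - No close model exists for such a densely functionalised pair.
- **Comparison:** the chosen plan uses polarity-defined partners: the attachment point of ring B is fixed by the bromine of 5, and divalent copper is too weak an oxidant to touch arenes or olefins.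

**Alternative 3:** Aryne annulation.
- **Cut:** O1–C8a and C4–C4a. Ring A becomes 3,5-bis(methoxymethoxy)-2,4-bis(3-methylbut-2-en-1-yl)-6-(trimethylsilyl)phenyl trifluoromethanesulfonate A6, which CsF would turn into the aryne 3,5-bis(methoxymethoxy)-4,6-bis(3-methylbut-2-en-1-yl)-1,2-didehydrobenzene A7. The partner is methyl 3-hydroxy-2-[2-methoxy-4-(methoxymethoxy)phenyl]prop-2-enoate A8.
- **Forward step:** the enol oxygen of A8 adds at C8a and the C4a anion acylates on the ester, giving 3-[2-methoxy-4-(methoxymethoxy)phenyl]-5,7-bis(methoxymethoxy)-6,8-bis(3-methylbut-2-en-1-yl)-4H-chromen-4-one A9, the same substance as 10.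
- **Merits:** no oxidant and no silyl group at C2, so one step is saved after ring closure. The C5 acetal oxygen inductively favours attack at the remote aryne carbon C8a, which is the required sense.
- **Weak points:**
  - A6 is a hexasubstituted benzene with five different substituent types and would cost more steps than the whole chosen route.
  - Formyl-ester nucleophiles usually attack arynes through carbon (acyl-alkylation), not oxygen.
  - C8a is shielded by the C8 prenyl group, and the prenyl olefins are ene partners for an aryne.
- **Comparison:** the chosen plan's ring A component 4 is two steps from 1, and its one extra step (fluoride desilylation) is cheap.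

Key step: step 5

## Route

Step 1
Reactants: 1 2,4,6-trihydroxybenzaldehyde; 2 prenyl bromide (1-bromo-3-methylbut-2-ene)
Product: 3 2,4,6-trihydroxy-3,5-bis(3-methylbut-2-en-1-yl)benzaldehyde
Conditions: 2 (2.1 equiv), KOH (10% aq.), 0 °C → rt
Reagents that add atoms: none
Why: C-alkylation of a phloroglucinol phenolate in water, the reaction type used to diprenylate acylphloroglucinols; hydrogen bonding to the phenolate oxygens directs the allylic bromide to carbon, and the two open ring carbons are equivalent, so the dialkylated product has only one possible constitution. Geminally dialkylated and O-alkylated by-products are expected and are removed by chromatography.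

Step 2
Reactants: 3 2,4,6-trihydroxy-3,5-bis(3-methylbut-2-en-1-yl)benzaldehyde
Product: 4 2-hydroxy-4,6-bis(methoxymethoxy)-3,5-bis(3-methylbut-2-en-1-yl)benzaldehyde
Conditions: MOMCl (2.2 equiv), i-Pr2NEt, CH2Cl2, 0 °C → rt
Reagents that add atoms: chloromethyl methyl ether, COCCl
Why: O-alkylation of phenols with an α-chloro ether; the C4 hydroxyl (para to the formyl group, most acidic) reacts first, then one of the two equivalent ortho hydroxyls, after which the last hydroxyl is held in a hydrogen bond to the formyl oxygen and resists alkylation, as is usual for 2,4,6-trihydroxyaryl carbonyl compounds.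

Step 3
Reactants: 5 4-bromo-3-methoxyphenol
Product: 6 1-bromo-2-methoxy-4-(methoxymethoxy)benzene
Conditions: MOMCl (1.2 equiv), i-Pr2NEt, CH2Cl2, 0 °C → rt
Reagents that add atoms: chloromethyl methyl ether, COCCl
Why: Standard O-alkylation of an unhindered phenol with chloromethyl methyl ether; the aryl bromide and methyl ether are inert.

Step 4
Reactants: 6 1-bromo-2-methoxy-4-(methoxymethoxy)benzene; 7 ethynyltrimethylsilane
Product: 8 {[2-methoxy-4-(methoxymethoxy)phenyl]ethynyl}trimethylsilane
Conditions: 7 (1.3 equiv), PdCl2(PhCN)2 (3 mol %), P(t-Bu)3 (6 mol %), CuI (2 mol %), i-Pr2NH, dioxane, rt → 45 °C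
Reagents that add atoms: none
Why: Sonogashira coupling; the bulky, electron-rich phosphine allows oxidative addition of the electron-rich, ortho-substituted aryl bromide to zerovalent palladium near room temperature, which keeps the volatile alkyne in solution and the C–Si bond intact.

Step 5
Reactants: 4 2-hydroxy-4,6-bis(methoxymethoxy)-3,5-bis(3-methylbut-2-en-1-yl)benzaldehyde; 8 {[2-methoxy-4-(methoxymethoxy)phenyl]ethynyl}trimethylsilane
Product: 9 3-[2-methoxy-4-(methoxymethoxy)phenyl]-5,7-bis(methoxymethoxy)-6,8-bis(3-methylbut-2-en-1-yl)-2-(trimethylsilyl)-4H-chromen-4-one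
Conditions: [Cp*Rh(MeCN)3](SbF6)2 (5 mol %), Cu(OAc)2 (2.2 equiv), 8 (1.3 equiv), ClCH2CH2Cl, 90 °C, N2
Reagents that add atoms: none
Why: This is the known trivalent-rhodium oxidative [4+2] annulation of salicylaldehydes with internal alkynes to chromones, run with a preformed silver-free cationic Cp*Rh complex so that no silver salt can strip silicon from 8 or add the free phenol of 4 to its neighbouring prenyl olefin. The C2 hydroxyl of 4 binds rhodium as a phenoxide, and acetate-assisted cleavage of the formyl C–H bond gives a five-membered acyl rhodacycle. Alkyne 8 inserts into the rhodium–acyl bond (C3–C4) to give a seven-membered oxa-rhodacycle, and ring C closes by C–O reductive elimination from it (O1–C2), a metal-templated closure and not a conjugate addition; two Cu(OAc)2 then return monovalent rhodium to the trivalent state. The selectivity needed is the orientation of insertion: the acyl group must migrate to the aryl-bearing carbon and rhodium must take the silyl-bearing one. Three features of 8 favour this: SiMe3 is the larger group and avoids the acyl carbon flanked by O–Rh and OMOM; a carbon–metal bond α to silicon is stabilised; and the donor-substituted aryl ring polarises the triple bond so that the silyl-bearing carbon is the electron-rich end that binds the cationic metal, the same preference that places silicon next to the heteroatom in the Larock heteroannulation. The prenyl olefins are trisubstituted and meta to the formyl group, so hydroacylation does not compete, and the acetals meet only acetate-buffered acetic acid. No stereocentre is formed. Any 10 that arises by loss of silicon from 9 in the flask is carried forward, since both converge in step 6.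

Step 6
Reactants: 9 3-[2-methoxy-4-(methoxymethoxy)phenyl]-5,7-bis(methoxymethoxy)-6,8-bis(3-methylbut-2-en-1-yl)-2-(trimethylsilyl)-4H-chromen-4-one
Product: 10 3-[2-methoxy-4-(methoxymethoxy)phenyl]-5,7-bis(methoxymethoxy)-6,8-bis(3-methylbut-2-en-1-yl)-4H-chromen-4-one
Conditions: Bu4NF (1.2 equiv, 1 M in THF), wet THF, 0 °C → rt
Reagents that add atoms: none
Why: Fluoride-induced protodesilylation of a heteroaryl-type vinylsilane, as practised on 2-silyl benzofurans and indoles; the silicate releases an sp2 carbanion at C2 that is stabilised by the adjacent ring oxygen and is protonated by water. Acetals, olefins and the methyl ether are inert, and low temperature with near-stoichiometric fluoride limits attack of hydroxide at C2.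

Step 7
Reactants: 10 3-[2-methoxy-4-(methoxymethoxy)phenyl]-5,7-bis(methoxymethoxy)-6,8-bis(3-methylbut-2-en-1-yl)-4H-chromen-4-one
Product: 11 5,7-dihydroxy-3-(4-hydroxy-2-methoxyphenyl)-6,8-bis(3-methylbut-2-en-1-yl)-4H-chromen-4-one
Conditions: HCl (3 M aq.), MeOH–THF, 40 °C
Reagents that add atoms: none
Why: Acid-catalysed acetal exchange with methanol, the usual cleavage of aryl methoxymethyl ethers in prenylated flavonoids; each acetal leaves as dimethoxymethane, the C5 acetal first with help from the carbonyl oxygen. Dilute acid and moderate temperature are chosen so that the freed phenols do not add to the prenyl olefins.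

## Compound list

1 | 2,4,6-trihydroxybenzaldehyde | O=Cc1c(O)cc(O)cc1O | starting material
2 | prenyl bromide (1-bromo-3-methylbut-2-ene) | CC(C)=CCBr | starting material
3 | 2,4,6-trihydroxy-3,5-bis(3-methylbut-2-en-1-yl)benzaldehyde | O=Cc1c(O)c(CC=C(C)C)c(O)c(CC=C(C)C)c1O | intermediate
4 | 2-hydroxy-4,6-bis(methoxymethoxy)-3,5-bis(3-methylbut-2-en-1-yl)benzaldehyde | O=Cc1c(O)c(CC=C(C)C)c(OCOC)c(CC=C(C)C)c1OCOC | intermediate
5 | 4-bromo-3-methoxyphenol | COc1cc(O)ccc1Br | starting material
6 | 1-bromo-2-methoxy-4-(methoxymethoxy)benzene | COCOc1ccc(Br)c(OC)c1 | intermediate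
7 | ethynyltrimethylsilane | C#C[Si](C)(C)C | starting material
8 | {[2-methoxy-4-(methoxymethoxy)phenyl]ethynyl}trimethylsilane | C[Si](C)(C)C#Cc1ccc(OCOC)cc1OC | intermediate
9 | 3-[2-methoxy-4-(methoxymethoxy)phenyl]-5,7-bis(methoxymethoxy)-6,8-bis(3-methylbut-2-en-1-yl)-2-(trimethylsilyl)-4H-chromen-4-one | COCOc1ccc(-c2c([Si](C)(C)C)oc3c(CC=C(C)C)c(OCOC)c(CC=C(C)C)c(OCOC)c3c2=O)c(OC)c1 | intermediate
10 | 3-[2-methoxy-4-(methoxymethoxy)phenyl]-5,7-bis(methoxymethoxy)-6,8-bis(3-methylbut-2-en-1-yl)-4H-chromen-4-one | COCOc1ccc(-c2coc3c(CC=C(C)C)c(OCOC)c(CC=C(C)C)c(OCOC)c3c2=O)c(OC)c1 | intermediate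
11 | 5,7-dihydroxy-3-(4-hydroxy-2-methoxyphenyl)-6,8-bis(3-methylbut-2-en-1-yl)-4H-chromen-4-one (no stereocentre) | COc1cc(O)ccc1-c1coc2c(CC=C(C)C)c(O)c(CC=C(C)C)c(O)c2c1=O | target

## Step count and risk

Total: 7 steps. Longest linear sequence: 5 steps (steps 1, 2, 5, 6, 7 from 1; equally steps 3, 4, 5, 6, 7 from 5).

**Step 5 (key step).**
- Risks: insertion of the alkyne in the opposite orientation; decarbonylation of the crowded acyl rhodium intermediate before insertion; copper-mediated loss of silicon from 8 before it inserts, which removes the steering group.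
- Fallback: sets out from 4 and 6 and returns at 10, replacing aldehyde C–H activation by the enaminone, iodochromone and cross-coupling sequence.
  - MeMgBr (3 equiv, THF, −78 → 0 °C) adds to 4 to give racemic 2-(1-hydroxyethyl)-3,5-bis(methoxymethoxy)-4,6-bis(3-methylbut-2-en-1-yl)phenol F1.
  - MnO2 in CH2Cl2 oxidises the benzylic alcohol to 1-[2-hydroxy-4,6-bis(methoxymethoxy)-3,5-bis(3-methylbut-2-en-1-yl)phenyl]ethan-1-one F2.
  - N,N-Dimethylformamide dimethyl acetal at 90 °C gives (E)-3-(dimethylamino)-1-[2-hydroxy-4,6-bis(methoxymethoxy)-3,5-bis(3-methylbut-2-en-1-yl)phenyl]prop-2-en-1-one F3 (identical with A3).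
  - I2 and pyridine in CHCl3 at 0 °C close it to 3-iodo-5,7-bis(methoxymethoxy)-6,8-bis(3-methylbut-2-en-1-yl)-4H-chromen-4-one F4. The enamine carbon is far more nucleophilic than the trisubstituted olefins, and the only free hydroxyl is consumed in the ring closure.
  - Bromide 6 is converted with n-BuLi and B(OiPr)3 (THF, −78 °C, aqueous work-up) into [2-methoxy-4-(methoxymethoxy)phenyl]boronic acid F5.
  - Suzuki–Miyaura coupling of F4 with F5 (Pd(dppf)Cl2, K2CO3, dioxane–water, 80 °C) gives 10.

**Step 1.**
- Risks: over-alkylation to geminally diprenylated, dearomatised products; competing O-alkylation; incomplete second alkylation.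
- Fallback: sets out from 1 and returns at 4, replacing steps 1 and 2; the prenyl groups are introduced by cross-coupling.
  - MOMCl (2.2 equiv) and i-Pr2NEt convert 1 into 2-hydroxy-4,6-bis(methoxymethoxy)benzaldehyde F6.
  - N-Iodosuccinimide (2.2 equiv, CH2Cl2, 0 °C) iodinates both open, doubly oxygen-activated positions to give 2-hydroxy-3,5-diiodo-4,6-bis(methoxymethoxy)benzaldehyde F7.
  - Double Stille coupling with tributyl(3-methylbut-2-en-1-yl)stannane (Pd(PPh3)4, DMF, 90 °C) gives 4.

**Step 6.**
- Risks: hydroxide formed from wet fluoride attacks C2 of the unmasked pyranone, with ring opening and loss of C2; cleavage of the hindered C2–Si bond is sluggish.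
- Fallback: sets out from 9 and returns at 11, bypassing 10 by reversing the order of the two deprotections.
  - 3 M HCl in MeOH–THF at 40 °C removes the acetals first, giving 5,7-dihydroxy-3-(4-hydroxy-2-methoxyphenyl)-6,8-bis(3-methylbut-2-en-1-yl)-2-(trimethylsilyl)-4H-chromen-4-one F8.
  - KF in MeOH at rt then cleaves the C–Si bond. Under fluoride the C7 hydroxyl, a vinylogous acid, is deprotonated, and the phenoxide deactivates C2 toward nucleophiles.

**Step 7.**
- Risks: acid-catalysed addition of the freed C5 and C7 phenols to the adjacent prenyl olefins (chroman formation) or hydration of the olefins, competing with cleavage of the hindered C7 acetal.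
- Fallback: sets out from 3 and 5 and returns at 11; the acetals are replaced by 2-(trimethylsilyl)ethoxymethyl ethers so that the endgame needs fluoride only. SEMCl stands for [2-(chloromethoxy)ethyl]trimethylsilane.
  - SEMCl and i-Pr2NEt convert 3 into 2-hydroxy-3,5-bis(3-methylbut-2-en-1-yl)-4,6-bis{[2-(trimethylsilyl)ethoxy]methoxy}benzaldehyde F9.
  - SEMCl and i-Pr2NEt convert 5 into {2-[(4-bromo-3-methoxyphenoxy)methoxy]ethyl}trimethylsilane F10.
  - Sonogashira coupling of F10 with 7 as in step 4 gives {[2-methoxy-4-{[2-(trimethylsilyl)ethoxy]methoxy}phenyl]ethynyl}trimethylsilane F11.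
  - Annulation of F9 with F11 as in step 5 gives 3-[2-methoxy-4-{[2-(trimethylsilyl)ethoxy]methoxy}phenyl]-6,8-bis(3-methylbut-2-en-1-yl)-2-(trimethylsilyl)-5,7-bis{[2-(trimethylsilyl)ethoxy]methoxy}-4H-chromen-4-one F12.
  - Bu4NF in THF–DMPU at 60 °C removes the C2 silyl group and all three ether groups in one operation to give 11.

## Further compounds

F1 | step 5 | 2-(1-hydroxyethyl)-3,5-bis(methoxymethoxy)-4,6-bis(3-methylbut-2-en-1-yl)phenol (racemic) | CC(O)c1c(O)c(CC=C(C)C)c(OCOC)c(CC=C(C)C)c1OCOC
F2 | step 5 | 1-[2-hydroxy-4,6-bis(methoxymethoxy)-3,5-bis(3-methylbut-2-en-1-yl)phenyl]ethan-1-one | CC(=O)c1c(O)c(CC=C(C)C)c(OCOC)c(CC=C(C)C)c1OCOC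
F3 | step 5 | (E)-3-(dimethylamino)-1-[2-hydroxy-4,6-bis(methoxymethoxy)-3,5-bis(3-methylbut-2-en-1-yl)phenyl]prop-2-en-1-one | CN(C)/C=C/C(=O)c1c(O)c(CC=C(C)C)c(OCOC)c(CC=C(C)C)c1OCOC
F4 | step 5 | 3-iodo-5,7-bis(methoxymethoxy)-6,8-bis(3-methylbut-2-en-1-yl)-4H-chromen-4-one | COCOc1c(CC=C(C)C)c(OCOC)c(CC=C(C)C)c2occ(I)c(=O)c12
F5 | step 5 | [2-methoxy-4-(methoxymethoxy)phenyl]boronic acid | COCOc1ccc(B(O)O)c(OC)c1
F6 | step 1 | 2-hydroxy-4,6-bis(methoxymethoxy)benzaldehyde | O=Cc1c(O)cc(OCOC)cc1OCOC
F7 | step 1 | 2-hydroxy-3,5-diiodo-4,6-bis(methoxymethoxy)benzaldehyde | O=Cc1c(O)c(I)c(OCOC)c(I)c1OCOC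
F8 | step 6 | 5,7-dihydroxy-3-(4-hydroxy-2-methoxyphenyl)-6,8-bis(3-methylbut-2-en-1-yl)-2-(trimethylsilyl)-4H-chromen-4-one | COc1cc(O)ccc1-c1c([Si](C)(C)C)oc2c(CC=C(C)C)c(O)c(CC=C(C)C)c(O)c2c1=O
F9 | step 7 | 2-hydroxy-3,5-bis(3-methylbut-2-en-1-yl)-4,6-bis{[2-(trimethylsilyl)ethoxy]methoxy}benzaldehyde | O=Cc1c(O)c(CC=C(C)C)c(OCOCC[Si](C)(C)C)c(CC=C(C)C)c1OCOCC[Si](C)(C)C
F10 | step 7 | {2-[(4-bromo-3-methoxyphenoxy)methoxy]ethyl}trimethylsilane | COc1cc(OCOCC[Si](C)(C)C)ccc1Br
F11 | step 7 | {[2-methoxy-4-{[2-(trimethylsilyl)ethoxy]methoxy}phenyl]ethynyl}trimethylsilane | COc1cc(OCOCC[Si](C)(C)C)ccc1C#C[Si](C)(C)C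
F12 | step 7 | 3-[2-methoxy-4-{[2-(trimethylsilyl)ethoxy]methoxy}phenyl]-6,8-bis(3-methylbut-2-en-1-yl)-2-(trimethylsilyl)-5,7-bis{[2-(trimethylsilyl)ethoxy]methoxy}-4H-chromen-4-one | COc1cc(OCOCC[Si](C)(C)C)ccc1-c1c([Si](C)(C)C)oc2c(CC=C(C)C)c(OCOCC[Si](C)(C)C)c(CC=C(C)C)c(OCOCC[Si](C)(C)C)c2c1=O
A1 | alternative 1 | 3-[2-methoxy-4-(methoxymethoxy)phenyl]-5,7-bis[(2-methylbut-3-en-2-yl)oxy]-4H-chromen-4-one | COCOc1ccc(-c2coc3cc(OC(C)(C)C=C)cc(OC(C)(C)C=C)c3c2=O)c(OC)c1
A2 | alternative 1 | 5,7-dihydroxy-3-[2-methoxy-4-(methoxymethoxy)phenyl]-6,8-bis(3-methylbut-2-en-1-yl)-4H-chromen-4-one | COCOc1ccc(-c2coc3c(CC=C(C)C)c(O)c(CC=C(C)C)c(O)c3c2=O)c(OC)c1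
A3 | alternative 2 | (E)-3-(dimethylamino)-1-[2-hydroxy-4,6-bis(methoxymethoxy)-3,5-bis(3-methylbut-2-en-1-yl)phenyl]prop-2-en-1-one | CN(C)/C=C/C(=O)c1c(O)c(CC=C(C)C)c(OCOC)c(CC=C(C)C)c1OCOC
A4 | alternative 2 | 3-methoxyphenol | COc1cccc(O)c1
A5 | alternative 2 | 3-(4-hydroxy-2-methoxyphenyl)-5,7-bis(methoxymethoxy)-6,8-bis(3-methylbut-2-en-1-yl)-4H-chromen-4-one | COCOc1c(CC=C(C)C)c(OCOC)c(CC=C(C)C)c2occ(-c3ccc(O)cc3OC)c(=O)c12
A6 | alternative 3 | 3,5-bis(methoxymethoxy)-2,4-bis(3-methylbut-2-en-1-yl)-6-(trimethylsilyl)phenyl trifluoromethanesulfonate | COCOc1c(CC=C(C)C)c(OCOC)c(CC=C(C)C)c(OS(=O)(=O)C(F)(F)F)c1[Si](C)(C)C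
A7 | alternative 3 | 3,5-bis(methoxymethoxy)-4,6-bis(3-methylbut-2-en-1-yl)-1,2-didehydrobenzene (aryne) | COCOC1=C(CC=C(C)C)C(OCOC)=C(CC=C(C)C)C#C1
A8 | alternative 3 | methyl 3-hydroxy-2-[2-methoxy-4-(methoxymethoxy)phenyl]prop-2-enoate (enol tautomer, geometry not fixed) | COC(=O)C(=CO)c1ccc(OCOC)cc1OC
A9 | alternative 3 | 3-[2-methoxy-4-(methoxymethoxy)phenyl]-5,7-bis(methoxymethoxy)-6,8-bis(3-methylbut-2-en-1-yl)-4H-chromen-4-one | COCOc1ccc(-c2coc3c(CC=C(C)C)c(OCOC)c(CC=C(C)C)c(OCOC)c3c2=O)c(OC)c1
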